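**Retrosynthetic overview**

1. The C3–O ester is cut last: the (Z)-4-acetoxy-2-methylbut-2-enoyl group is put on the cis alcohol by palladium-catalysed carbonylation of (Z)-3-iodobut-2-enyl acetate, so the Z geometry comes from the iodide.
2. Ring B (the dihydrofuran) is cut across O1–C7a and C2–C3: a formal (3+2) annulation of the C3–C3a–C7a unit of an ortho-fluorobenzaldehyde with a C2–O unit that is methacrolein with reversed polarity, a (Z)-γ-silyloxyallylboronate. Asymmetric allylboration and fluoride-triggered SNAr run in one flask.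
3. Enabling feature: the C5 acetyl group of ring A (the benzene ring) is para to C7a, so a fluorine at C7a can be displaced by an alkoxide; the C6 oxygen is meta to C7a and does not deactivate it; C2 and C3 carry vicinal oxygens, and only the C2 oxygen can reach C7a (five- against four-membered ring).
4. Ring A is bought as 4-fluoro-2-hydroxyacetophenone; the C3 carbon is added by bromination para to the hydroxyl and palladium-catalysed formylation. Ring B is the only ring formed, in step 6.

Key step: step 6

Remark: the target is the cis (2S,3S) isomer with a Z (angelate-type) enoate; cis in ring B corresponds to a syn 1,2-diol in the open chain, which is why a Z allylboronate is used.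

**Route**

Step 1
Reactants: 1 1-(4-fluoro-2-hydroxyphenyl)ethan-1-one
Product: 2 1-(5-bromo-4-fluoro-2-hydroxyphenyl)ethan-1-one
Conditions: NBS, MeCN, 0 °C → rt
Reagents that add atoms: N-bromosuccinimide, O=C1CCC(=O)N1Br
Why: Electrophilic aromatic bromination in which the hydroxyl group directs para, the fluorine ortho and the acetyl group meta, all to the same carbon (the later C3a), so one regioisomer should dominate.

Step 2
Reactants: 2 1-(5-bromo-4-fluoro-2-hydroxyphenyl)ethan-1-one
Product: 3 1-{5-bromo-4-fluoro-2-[(4-methoxybenzyl)oxy]phenyl}ethan-1-one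
Conditions: PMBCl, K2CO3, KI (cat.), DMF, 50 °C
Reagents that add atoms: 4-methoxybenzyl chloride, COc1ccc(CCl)cc1
Why: Williamson ether synthesis on the phenoxide, which removes the acidic phenol before the fluoride and carbonylation steps and leaves an ether that can be cleaved oxidatively at the end.

Step 3
Reactants: 3 1-{5-bromo-4-fluoro-2-[(4-methoxybenzyl)oxy]phenyl}ethan-1-one
Product: 4 5-acetyl-2-fluoro-4-[(4-methoxybenzyl)oxy]benzaldehyde
Conditions: CO/H2 (1:1, 5 bar), Pd(OAc)2 (1 mol%), n-BuP(1-Ad)2 (3 mol%), TMEDA, toluene, 100 °C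
Reagents that add atoms: carbon monoxide, [C-]#[O+]
Why: Palladium-catalysed reductive carbonylation (formylation) of an aryl bromide, by oxidative addition, CO insertion and hydrogenolysis of the acylpalladium, which should tolerate the ketone, the aryl fluoride and the benzyl-type ether.

Step 4
Reactants: 5 2-methylprop-2-en-1-ol
Product: 6 tert-butyldimethyl[(2-methylprop-2-en-1-yl)oxy]silane
Conditions: TBSCl, imidazole, CH2Cl2, 0 °C → rt
Reagents that add atoms: tert-butyldimethylsilyl chloride, CC(C)(C)[Si](C)(C)Cl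
Why: Standard silylation of a primary alcohol.

Step 5
Reactants: 6 tert-butyldimethyl[(2-methylprop-2-en-1-yl)oxy]silane
Product: 9 (Z)-tert-butyldimethyl{[2-methyl-3-(4,4,5,5-tetramethyl-1,3,2-dioxaborolan-2-yl)prop-1-en-1-yl]oxy}silane, via lithiated silyl ether 7 (not isolated), via lithium boronate complex 8 (not isolated)
Conditions: s-BuLi, THF, −78 °C; i-PrOBpin, −78 °C; HCl (1 equiv, Et2O), −78 °C → rt
Reagents that add atoms: 2-isopropoxy-4,4,5,5-tetramethyl-1,3,2-dioxaborolane, CC(C)OB1OC(C)(C)C(C)(C)O1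
Why: Deprotonation of the allyl silyl ether next to oxygen should give an oxygen-chelated (Z)-siloxyallyllithium, which boron electrophiles take up at the carbon remote from oxygen, so the enol ether keeps the Z geometry (the established access to (Z)-γ-oxyallyl boronates and stannanes).

Step 6
Reactants: 4 5-acetyl-2-fluoro-4-[(4-methoxybenzyl)oxy]benzaldehyde; 9 (Z)-tert-butyldimethyl{[2-methyl-3-(4,4,5,5-tetramethyl-1,3,2-dioxaborolan-2-yl)prop-1-en-1-yl]oxy}silane
Product: 12 1-[(2S,3S)-3-hydroxy-6-[(4-methoxybenzyl)oxy]-2-(prop-1-en-2-yl)-2,3-dihydro-1-benzofuran-5-yl]ethan-1-one (cis), via borate adduct 10 (not isolated), via C2 alkoxide 11 (not isolated)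
Conditions: (R)-TRIP phosphoric acid (5 mol%), 4 Å MS, toluene, −30 °C; then Bu4NF (2 equiv, THF), DMF, 0 → 50 °C
Reagents that add atoms: none
Why: In the first stage the phosphoric acid activates boronate 9 by hydrogen bonding and the allyl unit is transferred through a closed six-membered chair transition state (closest known reaction type: chiral-phosphoric-acid-catalysed syn-alkoxyallylboration of aryl aldehydes with (Z)-γ-oxyallyl pinacolboronates), which forms the C2–C3 bond at the aldehyde only, the ortho-alkoxy aryl ketone being far less electrophilic. C3 is set by the catalyst, (R)-TRIP being chosen because it is expected to expose the Re face of an aryl aldehyde, and C2 is set relative to C3 by the Z geometry of 9, whose silyloxy group sits axial in the chair and should give the syn (1S,2S) adduct 10. In the second stage fluoride removes the silyl group (closest known reaction type: fluoride-triggered desilylative SNAr etherification of activated aryl fluorides) and the C2 alkoxide 11 closes ring B by 5-exo-trig addition to C7a and loss of fluoride, the Meisenheimer intermediate being stabilised by the para acetyl group; the fluoride set free carries the sequence on. Site selectivity in the ring closure is secured by ring size, since the C3 oxygen could only form a four-membered ring, and the PMB ether at C6 is meta to C7a and leaves its electrophilicity intact. Neither stereocentre is touched in the ring closure, so the syn adduct should become the cis (2S,3S) alcohol 12. The step therefore needs face selectivity at the aldehyde (catalyst), syn selectivity (alkene geometry of 9) and chemoselectivity for aldehyde over ketone (inherent reactivity).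

Step 7
Reactants: 13 but-2-yn-1-ol
Product: 15 (Z)-3-iodobut-2-en-1-ol, via cyclic alkenylalanate 14 (not isolated)
Conditions: NaAlH2(OCH2CH2OMe)2, THF, 0 °C → rt; then I2, −78 °C → rt
Reagents that add atoms: iodine, II
Why: Alkoxide-directed trans-hydroalumination of the propargylic alcohol places aluminium on C3 cis to the CH2O group, and iodinolysis with retention should give the Z iodide.

Step 8
Reactants: 15 (Z)-3-iodobut-2-en-1-ol
Product: 16 (Z)-3-iodobut-2-en-1-yl acetate
Conditions: Ac2O, pyridine, DMAP (cat.), CH2Cl2, 0 °C → rt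
Reagents that add atoms: acetic anhydride, CC(=O)OC(C)=O
Why: Acetylation of the primary allylic alcohol, which cannot affect the alkene geometry.

Step 9
Reactants: 12 1-[(2S,3S)-3-hydroxy-6-[(4-methoxybenzyl)oxy]-2-(prop-1-en-2-yl)-2,3-dihydro-1-benzofuran-5-yl]ethan-1-one; 16 (Z)-3-iodobut-2-en-1-yl acetate
Product: 17 (2S,3S)-5-acetyl-6-[(4-methoxybenzyl)oxy]-2-(prop-1-en-2-yl)-2,3-dihydro-1-benzofuran-3-yl (2Z)-4-(acetyloxy)-2-methylbut-2-enoate
Conditions: CO (1 atm), Pd(OAc)2 (10 mol%), Xantphos (12 mol%), Et3N, toluene, 60 °C (16 in twofold excess)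
Reagents that add atoms: carbon monoxide, [C-]#[O+]
Why: Carbonylative esterification (alkoxycarbonylation of an alkenyl iodide) in which zerovalent palladium inserts into the C–I bond, CO insertion gives an acylpalladium and the C3 hydroxyl of 12 captures it, with retention of the alkene geometry, without carboxyl activation that could isomerise the Z enoate, and without touching C2 or C3.

Step 10
Reactants: 17 (2S,3S)-5-acetyl-6-[(4-methoxybenzyl)oxy]-2-(prop-1-en-2-yl)-2,3-dihydro-1-benzofuran-3-yl (2Z)-4-(acetyloxy)-2-methylbut-2-enoate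
Product: 18 (2S,3S)-5-acetyl-6-hydroxy-2-(prop-1-en-2-yl)-2,3-dihydro-1-benzofuran-3-yl (2Z)-4-(acetyloxy)-2-methylbut-2-enoate
Conditions: DDQ, CH2Cl2/pH 7 phosphate buffer (10:1), 0 °C → rt
Reagents that add atoms: none
Why: Oxidative cleavage of the PMB ether by DDQ under buffered, near-neutral conditions, which should be slower than for an alkyl PMB ether but should spare the benzylic ester, the allylic acetate, the Z enoate and the isopropenyl group.

**Compound list**

1 | 1-(4-fluoro-2-hydroxyphenyl)ethan-1-one | CC(=O)c1ccc(F)cc1O | starting material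
2 | 1-(5-bromo-4-fluoro-2-hydroxyphenyl)ethan-1-one | CC(=O)c1cc(Br)c(F)cc1O | intermediate
3 | 1-{5-bromo-4-fluoro-2-[(4-methoxybenzyl)oxy]phenyl}ethan-1-one | CC(=O)c1cc(Br)c(F)cc1OCc1ccc(OC)cc1 | intermediate
4 | 5-acetyl-2-fluoro-4-[(4-methoxybenzyl)oxy]benzaldehyde | CC(=O)c1cc(C=O)c(F)cc1OCc1ccc(OC)cc1 | intermediate
5 | 2-methylprop-2-en-1-ol | C=C(C)CO | starting material
6 | tert-butyldimethyl[(2-methylprop-2-en-1-yl)oxy]silane | C=C(C)CO[Si](C)(C)C(C)(C)C | intermediate
7 | oxygen-chelated (Z)-1-(tert-butyldimethylsilyloxy)-2-methylallyllithium, drawn as the α-lithio ether | C=C(C)C([Li])O[Si](C)(C)C(C)(C)C | intermediate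
8 | lithium [(Z)-3-(tert-butyldimethylsilyloxy)-2-methylallyl](isopropoxy)(pinacolato)borate | [Li+].CC(C)O[B-]1(C/C(C)=C\O[Si](C)(C)C(C)(C)C)OC(C)(C)C(C)(C)O1 | intermediate
9 | (Z)-tert-butyldimethyl{[2-methyl-3-(4,4,5,5-tetramethyl-1,3,2-dioxaborolan-2-yl)prop-1-en-1-yl]oxy}silane | CC(C)(C)[Si](C)(C)O/C=C(/C)CB1OC(C)(C)C(C)(C)O1 | intermediate
10 | 2-{[(1S,2S)-1-{5-acetyl-2-fluoro-4-[(4-methoxybenzyl)oxy]phenyl}-2-(tert-butyldimethylsilyloxy)-3-methylbut-3-en-1-yl]oxy}-4,4,5,5-tetramethyl-1,3,2-dioxaborolane | C=C(C)[C@H](O[Si](C)(C)C(C)(C)C)[C@@H](OB1OC(C)(C)C(C)(C)O1)c1cc(C(C)=O)c(OCc2ccc(OC)cc2)cc1F | intermediate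
11 | tetrabutylammonium (1S,2S)-1-{5-acetyl-2-fluoro-4-[(4-methoxybenzyl)oxy]phenyl}-1-hydroxy-3-methylbut-3-en-2-olate | C=C(C)[C@H]([O-])[C@@H](O)c1cc(C(C)=O)c(OCc2ccc(OC)cc2)cc1F.CCCC[N+](CCCC)(CCCC)CCCC | intermediate
12 | 1-[(2S,3S)-3-hydroxy-6-[(4-methoxybenzyl)oxy]-2-(prop-1-en-2-yl)-2,3-dihydro-1-benzofuran-5-yl]ethan-1-one (cis) | C=C(C)[C@@H]1Oc2cc(OCc3ccc(OC)cc3)c(C(C)=O)cc2[C@@H]1O | intermediate
13 | but-2-yn-1-ol | CC#CCO | starting material
14 | sodium 2,2-bis(2-methoxyethoxy)-3-methyl-5H-1,2-oxaaluminol-2-uide (cyclic alkenylalanate) | CC1=CCO[Al-]1(OCCOC)OCCOC.[Na+] | intermediate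
15 | (Z)-3-iodobut-2-en-1-ol | C/C(I)=C/CO | intermediate
16 | (Z)-3-iodobut-2-en-1-yl acetate | C/C(I)=C/COC(C)=O | intermediate
17 | (2S,3S)-5-acetyl-6-[(4-methoxybenzyl)oxy]-2-(prop-1-en-2-yl)-2,3-dihydro-1-benzofuran-3-yl (2Z)-4-(acetyloxy)-2-methylbut-2-enoate | C=C(C)[C@@H]1Oc2cc(OCc3ccc(OC)cc3)c(C(C)=O)cc2[C@@H]1OC(=O)/C(C)=C\COC(C)=O | intermediate
18 | (2S,3S)-5-acetyl-6-hydroxy-2-(prop-1-en-2-yl)-2,3-dihydro-1-benzofuran-3-yl (2Z)-4-(acetyloxy)-2-methylbut-2-enoate | C=C(C)[C@@H]1Oc2cc(O)c(C(C)=O)cc2[C@@H]1OC(=O)/C(C)=C\COC(C)=O | target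

**Step count and risks**

Total step count: 10. Longest linear sequence: 6 steps (steps 1, 2, 3, 6, 9, 10).

Steps most likely to fail:

1. Step 6. The phosphoric acid may not control the aldehyde face with a hindered, trisubstituted Z enol ether boronate, or may protonate the silyl enol ether before the C–C bond forms; either would erode enantiomeric or syn purity. The fallback replaces catalyst control by stoichiometric reagent control and sets out from 6 and 4. Lithiated ether 7, made from 6 as in step 5, is treated with (+)-Ipc2BOMe (the enantiomer made from (−)-α-pinene) to give the lithium [(Z)-3-(tert-butyldimethylsilyloxy)-2-methylallyl](methoxy)diisopinocampheylborate F1. BF3·OEt2 at −78 °C removes the methoxide to leave the [(Z)-3-(tert-butyldimethylsilyloxy)-2-methylallyl]diisopinocampheylborane F2, which by the usual chair model should attack the Re face of 4 at −78 °C and give the syn (1S,2S) diisopinocampheylborinate F3. Bu4NF in THF/DMF, as in step 6, then frees alkoxide 11, and the route is rejoined at 12.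

2. Step 5. s-BuLi may remove a proton from the allylic methyl group instead of the O–CH2 group, silicon may shift from oxygen to carbon in 7, or boron may be taken up at the oxygen-bearing carbon. The fallback sets out from 5 and uses an acetal ether that chelates lithium and carries no silicon on oxygen. SEMCl and i-Pr2NEt give trimethyl(2-{[(2-methylprop-2-en-1-yl)oxy]methoxy}ethyl)silane F4; s-BuLi (THF, −78 °C) gives the chelated lithio ether F5; i-PrOBpin gives the lithium boronate complex F6 and, after HCl, the (Z)-γ-(SEM-oxy)allylboronate F7. With 4 under the allylboration conditions of step 6 this should give the borate adduct F8; Bu4NF in DMPU at 80 °C then fragments the SEM group to alkoxide 11, and the route is rejoined at 12.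

3. Step 9. Capture of the acylpalladium by the hindered secondary alcohol may be slow, and zerovalent palladium may ionise the allylic acetate and scramble the Z geometry. The fallback sets out from 16 and separates carbonylation from ester formation. Hydroxycarbonylation of 16 (CO 1 atm, Pd(OAc)2, PPh3, H2O, Et3N, DMF, rt) gives (Z)-4-acetoxy-2-methylbut-2-enoic acid F9. 2,4,6-Trichlorobenzoyl chloride and Et3N in toluene give the mixed anhydride F10, which acylates 12 on warming without a nucleophilic amine catalyst (Yamaguchi esterification in the variant used for angelates, to avoid Z to E isomerisation), and the route is rejoined at 17.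

**Further compounds**

F1 | step 6 | lithium [(Z)-3-(tert-butyldimethylsilyloxy)-2-methylallyl](methoxy)diisopinocampheylborate | [Li+].CO[B-](C/C(C)=C\O[Si](C)(C)C(C)(C)C)([C@H]1C[C@H]2C[C@@H]([C@@H]1C)C2(C)C)[C@H]1C[C@H]2C[C@@H]([C@@H]1C)C2(C)C
F2 | step 6 | [(Z)-3-(tert-butyldimethylsilyloxy)-2-methylallyl]diisopinocampheylborane | CC(C)(C)[Si](C)(C)O/C=C(/C)CB([C@H]1C[C@H]2C[C@@H]([C@@H]1C)C2(C)C)[C@H]1C[C@H]2C[C@@H]([C@@H]1C)C2(C)C
F3 | step 6 | (1S,2S)-1-{5-acetyl-2-fluoro-4-[(4-methoxybenzyl)oxy]phenyl}-2-(tert-butyldimethylsilyloxy)-3-methylbut-3-en-1-yl diisopinocampheylborinate | C=C(C)[C@H](O[Si](C)(C)C(C)(C)C)[C@@H](OB([C@H]1C[C@H]2C[C@@H]([C@@H]1C)C2(C)C)[C@H]1C[C@H]2C[C@@H]([C@@H]1C)C2(C)C)c1cc(C(C)=O)c(OCc2ccc(OC)cc2)cc1F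
F4 | step 5 | trimethyl(2-{[(2-methylprop-2-en-1-yl)oxy]methoxy}ethyl)silane | C=C(C)COCOCC[Si](C)(C)C
F5 | step 5 | oxygen-chelated lithiated SEM ether, drawn as the α-lithio ether | C=C(C)C([Li])OCOCC[Si](C)(C)C
F6 | step 5 | lithium (isopropoxy)[(Z)-2-methyl-3-{[2-(trimethylsilyl)ethoxy]methoxy}allyl](pinacolato)borate | [Li+].CC(C)O[B-]1(C/C(C)=C\OCOCC[Si](C)(C)C)OC(C)(C)C(C)(C)O1
F7 | step 5 | (Z)-trimethyl{2-[({[2-methyl-3-(4,4,5,5-tetramethyl-1,3,2-dioxaborolan-2-yl)prop-1-en-1-yl]oxy}methoxy)]ethyl}silane | C[Si](C)(C)CCOCO/C=C(/C)CB1OC(C)(C)C(C)(C)O1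
F8 | step 5 | 2-{[(1S,2S)-1-{5-acetyl-2-fluoro-4-[(4-methoxybenzyl)oxy]phenyl}-3-methyl-2-{[2-(trimethylsilyl)ethoxy]methoxy}but-3-en-1-yl]oxy}-4,4,5,5-tetramethyl-1,3,2-dioxaborolane | C=C(C)[C@H](OCOCC[Si](C)(C)C)[C@@H](OB1OC(C)(C)C(C)(C)O1)c1cc(C(C)=O)c(OCc2ccc(OC)cc2)cc1F
F9 | step 9 | (Z)-4-acetoxy-2-methylbut-2-enoic acid | CC(=O)OC/C=C(/C)C(=O)O
F10 | step 9 | (Z)-4-acetoxy-2-methylbut-2-enoic 2,4,6-trichlorobenzoic anhydride | CC(=O)OC/C=C(/C)C(=O)OC(=O)c1c(Cl)cc(Cl)cc1Cl
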